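In a one-step world starting material and coupling partner make target and nothing else, so ash, charged with 0.70 equiv of partner, should climb towards 70.0% target, but its last reading is 28%.

| flask | starting material | coupling partner | second substrate | third substrate | temperature | remark | time |
|---|---|---|---|---|---|---|---|
| ash | 24 mM | 0.70 equiv | 0.20 equiv | 5 equiv | 30 °C | run made earlier |  |
| birch | 24 mM | 0.47 equiv | 0.20 equiv | 5 equiv | 41 °C | run made earlier |  |
| elm | 24 mM | 1 equiv | 0.20 equiv | 5 equiv | 30 °C | run made earlier |  |
| oak | 24 mM | 0.70 equiv | 0.30 equiv | 5 equiv | 41 °C | run made earlier |  |
| west | 24 mM | 0.700 equiv | 0.200 equiv | 5.00 equiv | 35 °C | everything together at the start | 4.0 h |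
| north | 24 mM | 0.700 equiv | 0.200 equiv | 5.00 equiv (in portions, 2, over 50 min) | 35 °C | first portion at the start, last at 50 min | 4.0 h |
| north-east | 24 mM (fed, over 50 min) | 0.700 equiv | 0.200 equiv | 5.00 equiv | 35 °C | all else is in the flask from the start; the feed brings no volume worth counting | 4.0 h |
| south-west | 24 mM (fed, over 50 min) | 0.700 equiv | 0.200 equiv | 5.00 equiv |  | the addition at 5 °C, then warmed to 35 °C; the feed brings no volume worth counting | 4.0 h |

- ash (time / h: target / %, starting material / %): 0.200: 2, 91; 0.417: 13, 83; 1.00: 23, 73; 2.50: 28, 62
- birch (time / h: target / %, starting material / %): 0.333: 11, 82; 0.833: 19, 67; 1.50: 19, 59; 2.50: 17, 52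
- elm (time / h: target / %, starting material / %): 0.333: 17, 80; 0.833: 33, 66; 1.50: 35, 58; 2.50: 41, 50
- oak (time / h: target / %, starting material / %): 0.667: 26, 62; 1.33: 29, 56; 2.00: 25, 53; 2.50: 33, 50

(readings scatter by 2 percentage points)



- the flask with the highest amount of target, in percent of the starting material charged ("all alike" if they lie within 1.5 percentage points) (west / north / north-east / south-west / all alike)
- final target, as a percentage of the starting material charged, in west
- final target, as a percentage of the starting material charged, in north
- final target, as a percentage of the starting material charged, in north-east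
- final target, as a percentage of the starting material charged, in south-west

So I divide the target level each run reaches, as I read it, by the partner charged, and over ash, birch, elm and oak this gives 40.7% on average, from readings that scatter by 2 percentage points. I call this the partner's share: the percent of the charged partner that ends as target, its selectivity for target.

The share as read shows no trend across these runs, which span 30 °C to 41 °C, 0.47 equiv to 1 equiv of partner, and 0.20 equiv and 0.30 equiv of second substrate, but third substrate stands at 5 equiv in all of them. So I reckon west at 28.5%. North keeps back half of its third substrate until 50 min, and I commit to a share at or above 40.7%, which puts north at or above west. I put north-east, with its starting material fed in, below west, and south-west close to west.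

The forecast picks west, with west at 28%, north at 28%, north-east at 20% and south-west at 27%: "The top flasks are effectively tied".

The flasks give 30.7% in west, 34.7% in north, 24.4% in north-east and 29.5% in south-west, so north holds the most target.

    starting material + coupling partner → target (k = 0.780 M⁻¹ min⁻¹, Ea = 72.0 kJ mol⁻¹)
    second substrate + coupling partner → second product (k = 6.70 M⁻¹ min⁻¹, Ea = 47.0 kJ mol⁻¹)
    third substrate + coupling partner → third product (k = 0.0780 M⁻¹ min⁻¹, Ea = 61.0 kJ mol⁻¹)
    coupling partner → decomposition product (k = 3.60 × 10⁻⁶ min⁻¹, Ea = 110 kJ mol⁻¹)
    2 starting material → homo dimer (k = 0.0550 M⁻¹ min⁻¹, Ea = 71.0 kJ mol⁻¹)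
    (constants at 35 °C)

North's share is 49.6%, higher than the 40.7% I read off the earlier runs, and west's is 43.9%. North ends with 3.65 mM of third product against 4.71 mM in west, while second product stands at 4.71 mM and 4.65 mM. The neighbour of north with 2.00 equiv of third substrate gives 40.3% target, a share of 57.6%, and ends with 1.94 mM of third product.

Readings and results were computed for an exercise; the scatter is artificial.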